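**Analysis of the target**

The target is a flavone (2-aryl-4H-chromen-4-one) in which ring C is the 4-pyranone, ring B is a 2,4-dihydroxyphenyl group on C2, and ring A is a fully substituted benzene with hydroxyls at C5 and C7 and 3-methylbut-2-enyl (prenyl) groups at C6 and C8. There is no stereocentre and no alkene geometry to control, because each side-chain double bond ends in a gem-dimethyl carbon. The sensitive groups are the two trisubstituted alkenes, each ortho to phenolic oxygen: acid, strong Lewis acids and electrophilic halogen can add the neighbouring hydroxyl across the double bond (chroman formation), hydrogenation and oxidants are excluded, and the free tetraphenol is sensitive to air and base. The difficulty lies in ring A, because C-prenylation of a phloroglucinol or of a 5,7-dihydroxyflavone discriminates poorly between O and C, between C6 and C8, and between mono- and dialkylation. In addition the three ring-A oxygens have different fates: O1 becomes the ring-C ether, O5 the chelated peri-hydroxyl, and O7 the hydroxyl between the prenyl groups. The strategy rests on the alternating sequence C8a(O1)–C8(prenyl)–C7(O)–C6(prenyl)–C5(O)–C4a(H), which, read as ketene carbonyl carbon (C8a), the two carbons of a prenyl-substituted ynol ether (C8, C7) and the remaining three carbons of a prenyl- and alkoxy-substituted vinylketene (C6, C5, C4a), is what a cyclobutenone/alkyne benzannulation delivers. O1 emerges as the only free phenol and C4a as the only unsubstituted ring carbon, which are the two positions ring C needs.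

**Retrosynthetic reasoning**

25 from 24, 23 and 22. The last three operations only unmask oxygen: the two MOM ethers of ring B (25 from 24), the methyl ether on O5 (24 from 23) and the silyl ether on O7 (23 from 22). The silyl ether goes first while the material is still lipophilic. The chelation-assisted demethylation follows because it needs the C4 carbonyl next to O5. Protic acid is used only once, at the end and briefly, because it is the reagent class the prenyl groups tolerate least.

22 from 20 and 14. Ring C is cut at O1–C2 and at C4–C4a, with C4 introduced as a one-carbon carbonyl unit. In the forward sense, aryl iodide 20 undergoes carbonylative alkynylation with 14 to ynone 21, whose ortho hydroxyl closes the pyranone 6-endo. This cut uses the free O1–H and the C4a position that the ring-A construction leaves behind, and it brings in ring B as a simple terminal alkyne. Any disconnection that forms ring C before the prenyl groups are in place would bring back the C-prenylation problem.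

20 from 19. The C4a–I bond is cut. Phenol 19 has a single unsubstituted ring carbon, ortho to the free hydroxyl, so regiochemistry is not a question. The forward step only has to be chemoselective for the ring over the alkenes.

19 from 7 and 11 (key disconnection). Ring A is cut at C8a–C8, C7–C6 and C4a–C8a. Alkyne 11 supplies C8 (with its prenyl group) and C7 (with O7 as a silyl ether). Cyclobutenone 7 supplies C8a (its carbonyl carbon, which becomes the free O1 phenol), C6 (with the second prenyl group), C5 (with O5 as a methyl ether) and C4a (its methylene carbon). The gain is that ring A is assembled rather than substituted: both prenyl groups arrive already attached to the carbons that become C6 and C8, and the three oxygens emerge as OH, OMe and OSi in one step. The forward reaction must open 7 to vinylketene 15, add 11 in one orientation and aromatise, all under neutral thermal conditions.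

7 from 4 and 6; 4 from 1 and 2. The four-membered ring is cut into ketene 6 (generated from 5) and methoxyalkyne 4, whose polarisation fixes methoxy at C3 and prenyl at C2 of the cyclobutenone. Alkyne 4 is cut at its propargylic C–C bond into methoxyacetylide 3 and allylic bromide 2. Acetylide 3 is made from chloroacetal 1 by double elimination.

11 from 9 and 8. The siloxyalkyne is traced to ynolate 10, which arises from ester 9 by one-carbon carbenoid homologation. The prenyl-bearing CH2 of 9 migrates onto the new carbon, so the ester already contains the whole side chain. Ester 9 comes from acid 8.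

14 from 13 and 12. The alkyne is cut at C≡C back to aldehyde 13 (one-carbon homologation), and 13 is the bis-MOM ether of 12. MOM is chosen because it survives base, organometallics, the carbonylative coupling, the desilylation and the chelating Lewis acid, and leaves under conditions known to spare prenyl groups.

**Alternatives that were turned down**

Alternative 1: The C4a–C5 bond of ring A is disconnected with ring C already present as a 4-pyranone. The precursor is the keto ester methyl 4-{6-[2,4-bis(methoxymethoxy)phenyl]-4-oxo-4H-pyran-2-yl}-2,4-bis(3-methylbut-2-en-1-yl)-3-oxobutanoate A2.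
- Forward key step: base generates the vinylogous enolate of A2, whose pyranone α-carbon (future C4a) attacks the terminal ester (future C5) in a Claisen cyclisation. Enolisation aromatises ring A and gives 2-[2,4-bis(methoxymethoxy)phenyl]-5,7-dihydroxy-6,8-bis(3-methylbut-2-en-1-yl)-4H-chromen-4-one A1, which is the same compound as 24.
- For: the logic is biosynthetic, and in A1 both ring-A hydroxyls emerge free, so no silyl ether and no demethylation are needed. Compound A1 is one deprotection from the target. On protecting-group economy this route is stronger than the chosen one.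
- Against: A2 needs two prenyl groups on two different activated methine carbons of a polycarbonyl chain, where C- versus O-alkylation and mono- versus dialkylation are hard to control. A2 would be a mixture of diastereomers and tautomers. The cyclisation must beat retro-Claisen cleavage, base-induced opening of the pyranone and O-acylation, and it must attack an ester flanked by a prenylated methine.
- Comparison: the prenylation selectivity problem is moved from the arene to the keto ester A2 but not removed. The chosen route gives up the free O5 and O7 hydroxyls and in return fixes every ring-A position by connectivity in a neutral thermal step.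

Alternative 2: Ring C is disconnected at O1–C8a and C4–C4a.
- Forward key step: the C4a–C8a aryne is released by CsF from the silyl triflate 3,5-bis(methoxymethoxy)-4,6-bis(3-methylbut-2-en-1-yl)-2-(trimethylsilyl)phenyl trifluoromethanesulfonate A4. The aryne inserts into the acyl–oxygen bond of 3-[2,4-bis(methoxymethoxy)phenyl]prop-2-ynoic acid A5, and the resulting ortho-hydroxyaryl ynone closes to the flavone 2-[2,4-bis(methoxymethoxy)phenyl]-5,7-bis(methoxymethoxy)-6,8-bis(3-methylbut-2-en-1-yl)-4H-chromen-4-one A3.
- For: two ring-C bonds form in one metal-free operation without carbon monoxide. In A3 all four hydroxyls carry the same protecting group, so one acid step would take A3 to the target. The C5 alkoxy group of the aryne should direct the carboxylate oxygen of A5 to C8a as required. In convergence at ring C this is at least as strong as the chosen endgame.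
- Against: A4 is itself a hexasubstituted, doubly prenylated phloroglucinol with an ortho silyl triflate, so the ring-A problem is presupposed and made harder. The aryne carbon that must accept oxygen is flanked by a prenyl group. Arynes undergo ene reactions with alkenes bearing allylic hydrogens, and four such alkene termini are present per pair of molecules. Simple O-arylation of acid A5 competes with insertion.
- Comparison: the chosen route builds the ring that A4 would require and needs no high-energy intermediate next to the prenyl groups. What it gives up is the uniform protection of A3, which it replaces by three differentiated oxygens that are unmasked one after another.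

Alternative 3: C3–C4 and O1–C2 are disconnected.
- Forward key step: hydroxyl-directed insertion of trivalent rhodium ([Cp*RhCl2]2/AgSbF6) into the formyl C–H bond of the symmetric aldehyde 2,6-dihydroxy-4-(methoxymethoxy)-3,5-bis(3-methylbut-2-en-1-yl)benzaldehyde A7. Carbene transfer from the sulfoxonium ylide 1-[2,4-bis(methoxymethoxy)phenyl]-2-[dimethyl(oxo)-λ6-sulfanylidene]ethan-1-one A8 gives a 1,3-diketone, which condenses to the flavone 2-[2,4-bis(methoxymethoxy)phenyl]-5-hydroxy-7-(methoxymethoxy)-6,8-bis(3-methylbut-2-en-1-yl)-4H-chromen-4-one A6.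
- For: the symmetry of A7 removes any regiochemical question at ring C. In A6 the 5-hydroxyl emerges free and chelated and only MOM groups remain, so A6 is a single acid step from the target. Ylide A8 is a stable carbene surrogate that needs no diazo compound. From A7 this is shorter than the chosen endgame and avoids both iodination and carbon monoxide.
- Against: A7 again requires a diprenylated phloroglucinol aldehyde, which is the unselective C-prenylation, together with selective protection of the hydroxyl hemmed in by both prenyl groups. The [Cp*RhCl2]2/AgSbF6 system is Lewis acidic and is exposed to free phenols ortho to prenyl groups. The metal carbene formed from A8 can also cyclopropanate the electron-rich trisubstituted alkenes.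
- Comparison: after ring A this alternative is more economical than the chosen route, since A6 needs one deprotection where the chosen endgame needs three. It was turned down because it does not address how ring A is made, which is the main difficulty of this target.

Key step: step 7

Assumption: ketene (6) is not an article of commerce and is generated from acetone (5) immediately before use. The target has no stereocentre, so no step sets configuration.

**Route**

Step 1
Reactants: 1 chloroacetaldehyde dimethyl acetal (2-chloro-1,1-dimethoxyethane); 2 1-bromo-3-methylbut-2-ene (prenyl bromide)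
Product: 4 1-methoxy-5-methylhex-4-en-1-yne, via lithium methoxyacetylide 3 (not isolated)
Conditions: LiNEt2 (3.0 equiv, from Et2NH and n-BuLi), THF, 0 °C; then 2, HMPA (or DMPU), −78 °C to rt
Reagents that add atoms: none
Why: Three equivalents of amide base take the chloroacetal through two eliminations and a deprotonation to the alkoxyacetylide 3, a standard entry to 1-alkoxy-1-alkynes, and SN2 alkylation at the primary allylic bromide gives 4; the base is consumed before 4 exists, which protects the doubly activated CH2 of the skipped enyne from isomerisation.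

Step 2
Reactants: 4 1-methoxy-5-methylhex-4-en-1-yne; 5 acetone
Product: 7 3-methoxy-2-(3-methylbut-2-en-1-yl)cyclobut-2-en-1-one, via ketene 6 (not isolated)
Conditions: 5 through a ketene lamp (ca. 700 °C); gas stream of 6 (excess) into 4, CH2Cl2, 0 °C to rt
Reagents that add atoms: none
Why: Ketene–alkoxyalkyne (2+2) cycloaddition: the alkyne carbon remote from oxygen attacks the ketene carbonyl carbon, so methoxy ends at C3 and prenyl at C2 of the cyclobutenone; the unactivated trisubstituted alkene does not compete with the electron-rich ynol ether.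

Step 3
Reactants: 8 4-methylpent-3-enoic acid
Product: 9 ethyl 4-methylpent-3-enoate
Conditions: EtI, K2CO3, DMF, rt
Reagents that add atoms: iodoethane, CCI
Why: SN2 O-alkylation of the carboxylate under weakly basic conditions; acid-catalysed esterification is avoided because protonation of the trisubstituted alkene would close the γ-lactone.

Step 4
Reactants: 9 ethyl 4-methylpent-3-enoate
Product: 11 triisopropyl[(5-methylhex-4-en-1-yn-1-yl)oxy]silane, via lithium ynolate 10 (not isolated)
Conditions: CH2Br2 and lithium 2,2,6,6-tetramethylpiperidide (2.2 equiv each), THF, −78 °C; n-BuLi, −78 °C to rt; i-Pr3SiCl, −78 °C to rt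
Reagents that add atoms: dibromomethane, BrCBr; chlorotriisopropylsilane, CC(C)[Si](Cl)(C(C)C)C(C)C
Why: Kowalski ester homologation: dibromomethyllithium adds to the ester, the dibromo ketone enolate undergoes bromine–lithium exchange, and the carbenoid rearranges by 1,2-shift of the prenyl-bearing CH2 to ynolate 10; the bulky silyl chloride traps the ynolate on oxygen rather than carbon.

Step 5
Reactants: 12 2,4-dihydroxybenzaldehyde
Product: 13 2,4-bis(methoxymethoxy)benzaldehyde
Conditions: MOMCl, i-Pr2NEt, CH2Cl2, 0 to 40 °C
Reagents that add atoms: chloromethyl methyl ether, COCCl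
Why: Base-mediated acetal ether formation on both phenols; the hydrogen-bonded 2-hydroxyl needs excess reagent and gentle warming.

Step 6
Reactants: 13 2,4-bis(methoxymethoxy)benzaldehyde
Product: 14 1-ethynyl-2,4-bis(methoxymethoxy)benzene
Conditions: dimethyl (1-diazo-2-oxopropyl)phosphonate, K2CO3, MeOH, rt
Reagents that add atoms: dimethyl (1-diazo-2-oxopropyl)phosphonate, CC(=O)C(=[N+]=[N-])P(=O)(OC)OC
Why: Ohira–Bestmann homologation: the diazomethylphosphonate anion formed by methanolysis olefinates the aldehyde, and the diazoalkene loses N2 with 1,2-hydrogen shift; carbonate in methanol leaves the MOM ethers untouched.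

Step 7
Reactants: 7 3-methoxy-2-(3-methylbut-2-en-1-yl)cyclobut-2-en-1-one; 11 triisopropyl[(5-methylhex-4-en-1-yn-1-yl)oxy]silane
Product: 19 5-methoxy-2,4-bis(3-methylbut-2-en-1-yl)-3-[(triisopropylsilyl)oxy]phenol, via vinylketene 15 (not isolated), via vinylcyclobutenone 16 (not isolated), via dienylketene 17 (not isolated), via cyclohexadienone 18 (not isolated)
Conditions: 11 (1.3 equiv), toluene (ca. 0.5 M), sealed tube, argon, 80 °C then 110 °C
Reagents that add atoms: none
Why: On heating, 7 undergoes reversible four-electron electrocyclic opening (cleavage of its C1–C4 bond) to vinylketene 15. The siloxyalkyne 11 is polarised so that its carbon remote from oxygen is nucleophilic; it attacks the electrophilic ketene carbon of 15 in a regiospecific (2+2) cycloaddition that forms C8a–C8 and C7–C6 and gives the 4-vinylcyclobutenone 16. A second four-electron opening of 16 gives dienylketene 17, and six-electron disrotatory electrocyclisation of its (3E)-triene joins the ketene carbon to the methylene terminus (C8a–C4a), closing the six-membered carbocycle as dienone 18, which tautomerises to phenol 19. This is the Danheiser benzannulation of cyclobutenone-derived vinylketenes with siloxyalkynes, the known route to resorcinol monosilyl ethers, here applied to a 3-alkoxycyclobutenone. No stereocentre survives: the quaternary carbon of 16 forms racemic and is lost in the next ring opening. The selectivity the step needs is the orientation of the (2+2) event, and it is secured by the oxygen substituent of 11, which makes the prenyl-bearing alkyne carbon the nucleophile, so that one prenyl group ends between the free hydroxyl (future O1) and the silyl ether (O7), the other between the silyl ether and the methoxy group (O5), and a single ring carbon (future C4a) stays unsubstituted. Ketenes react through their C=C bond in (2+2) fashion rather than as dienes, and the unactivated prenyl alkenes cannot compete with the electron-rich ynol ether. The medium is neutral and metal-free, so both prenyl groups and the silyl ether should pass through unchanged.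

Step 8
Reactants: 19 5-methoxy-2,4-bis(3-methylbut-2-en-1-yl)-3-[(triisopropylsilyl)oxy]phenol
Product: 20 2-iodo-3-methoxy-4,6-bis(3-methylbut-2-en-1-yl)-5-[(triisopropylsilyl)oxy]phenol
Conditions: NIS (1.0 equiv), CH2Cl2, −40 to 0 °C, dark
Reagents that add atoms: N-iodosuccinimide, O=C1CCC(=O)N1I
Why: Electrophilic aromatic iodination at the only unsubstituted ring carbon, which is ortho to OH and OMe and para to the silyloxy group; cold, neutral, aprotic conditions keep the phenol a poor nucleophile, so iodoetherification of the neighbouring prenyl group should lag behind substitution on the very electron-rich ring.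

Step 9
Reactants: 20 2-iodo-3-methoxy-4,6-bis(3-methylbut-2-en-1-yl)-5-[(triisopropylsilyl)oxy]phenol; 14 1-ethynyl-2,4-bis(methoxymethoxy)benzene
Product: 22 2-[2,4-bis(methoxymethoxy)phenyl]-5-methoxy-6,8-bis(3-methylbut-2-en-1-yl)-7-[(triisopropylsilyl)oxy]-4H-chromen-4-one, via ynone 21 (not isolated)
Conditions: 14 (1.5 equiv), PdCl2(dppf) (5 mol %), CO (5 atm), Et2NH, 90 °C
Reagents that add atoms: carbon monoxide, [C-]#[O+]
Why: Carbonylative Sonogashira coupling (oxidative addition of the aryl iodide to zerovalent palladium, CO insertion, alkynyl transfer, reductive elimination) gives ynone 21, and the secondary amine promotes 6-endo conjugate addition of the ortho phenol, which closes ring C as the flavone rather than the aurone; CuI is left out to suppress direct alkynylation.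

Step 10
Reactants: 22 2-[2,4-bis(methoxymethoxy)phenyl]-5-methoxy-6,8-bis(3-methylbut-2-en-1-yl)-7-[(triisopropylsilyl)oxy]-4H-chromen-4-one
Product: 23 2-[2,4-bis(methoxymethoxy)phenyl]-7-hydroxy-5-methoxy-6,8-bis(3-methylbut-2-en-1-yl)-4H-chromen-4-one
Conditions: Bu4NF, AcOH (1:1), THF, 0 °C to rt
Reagents that add atoms: none
Why: Fluoride-induced cleavage of the aryl silyl ether; acetic acid buffers the acidic 7-phenoxide, and MOM ethers, the methyl ether and the prenyl groups are inert to fluoride.

Step 11
Reactants: 23 2-[2,4-bis(methoxymethoxy)phenyl]-7-hydroxy-5-methoxy-6,8-bis(3-methylbut-2-en-1-yl)-4H-chromen-4-one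
Product: 24 2-[2,4-bis(methoxymethoxy)phenyl]-5,7-dihydroxy-6,8-bis(3-methylbut-2-en-1-yl)-4H-chromen-4-one
Conditions: MgI2·OEt2 (4 equiv), THF, 50 °C; aqueous Na2S2O3 work-up
Reagents that add atoms: none
Why: Chelation-controlled ether cleavage: magnesium binds the C4 carbonyl and the peri 5-methoxy oxygen, and iodide removes the methyl group by SN2; this is the only methyl ether in the molecule, and MgI2 is a weak Lewis acid of the kind usually chosen when prenyl groups flank phenols.

Step 12
Reactants: 24 2-[2,4-bis(methoxymethoxy)phenyl]-5,7-dihydroxy-6,8-bis(3-methylbut-2-en-1-yl)-4H-chromen-4-one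
Product: 25 2-(2,4-dihydroxyphenyl)-5,7-dihydroxy-6,8-bis(3-methylbut-2-en-1-yl)-4H-chromen-4-one (target)
Conditions: 3 M aqueous HCl, MeOH, 45 °C, short reaction time
Reagents that add atoms: none
Why: Acid-catalysed acetal exchange removes both MOM groups as dimethoxymethane; moderate acid strength, mild temperature and short exposure are chosen because stronger acid would add the 5- and 7-hydroxyls across the prenyl double bonds.

**Compound list**

1 | chloroacetaldehyde dimethyl acetal (2-chloro-1,1-dimethoxyethane) | COC(CCl)OC | starting material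
2 | 1-bromo-3-methylbut-2-ene (prenyl bromide) | CC(C)=CCBr | starting material
3 | lithium methoxyacetylide | COC#C[Li] | intermediate (not isolated)
4 | 1-methoxy-5-methylhex-4-en-1-yne | COC#CCC=C(C)C | intermediate
5 | acetone | CC(C)=O | starting material
6 | ketene (ethenone) | C=C=O | intermediate (not isolated)
7 | 3-methoxy-2-(3-methylbut-2-en-1-yl)cyclobut-2-en-1-one | COC1=C(CC=C(C)C)C(=O)C1 | intermediate
8 | 4-methylpent-3-enoic acid | CC(C)=CCC(=O)O | starting material
9 | ethyl 4-methylpent-3-enoate | CCOC(=O)CC=C(C)C | intermediate
10 | lithium 5-methylhex-4-en-1-yn-1-olate (ynolate) | CC(C)=CCC#CO[Li] | intermediate (not isolated)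
11 | triisopropyl[(5-methylhex-4-en-1-yn-1-yl)oxy]silane | CC(C)=CCC#CO[Si](C(C)C)(C(C)C)C(C)C | intermediate
12 | 2,4-dihydroxybenzaldehyde | O=Cc1ccc(O)cc1O | starting material
13 | 2,4-bis(methoxymethoxy)benzaldehyde | COCOc1ccc(C=O)c(OCOC)c1 | intermediate
14 | 1-ethynyl-2,4-bis(methoxymethoxy)benzene | COCOc1ccc(C#C)c(OCOC)c1 | intermediate
15 | 3-methoxy-2-(3-methylbut-2-en-1-yl)buta-1,3-dien-1-one (vinylketene) | C=C(OC)C(CC=C(C)C)=C=O | intermediate (not isolated)
16 | 4-(1-methoxyethenyl)-2,4-bis(3-methylbut-2-en-1-yl)-3-[(triisopropylsilyl)oxy]cyclobut-2-en-1-one (racemic) | C=C(OC)C1(CC=C(C)C)C(=O)C(CC=C(C)C)=C1O[Si](C(C)C)(C(C)C)C(C)C | intermediate (not isolated)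
17 | (3E)-5-methoxy-2,4-bis(3-methylbut-2-en-1-yl)-3-[(triisopropylsilyl)oxy]hexa-1,3,5-trien-1-one (dienylketene) | O=C=C(CC=C(C)C)/C(O[Si](C(C)C)(C(C)C)C(C)C)=C(CC=C(C)C)\C(OC)=C | intermediate (not isolated)
18 | 5-methoxy-2,4-bis(3-methylbut-2-en-1-yl)-3-[(triisopropylsilyl)oxy]cyclohexa-2,4-dien-1-one | O=C1CC(OC)=C(CC=C(C)C)C(O[Si](C(C)C)(C(C)C)C(C)C)=C1CC=C(C)C | intermediate (not isolated)
19 | 5-methoxy-2,4-bis(3-methylbut-2-en-1-yl)-3-[(triisopropylsilyl)oxy]phenol | COc1cc(O)c(CC=C(C)C)c(O[Si](C(C)C)(C(C)C)C(C)C)c1CC=C(C)C | intermediate
20 | 2-iodo-3-methoxy-4,6-bis(3-methylbut-2-en-1-yl)-5-[(triisopropylsilyl)oxy]phenol | COc1c(I)c(O)c(CC=C(C)C)c(O[Si](C(C)C)(C(C)C)C(C)C)c1CC=C(C)C | intermediate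
21 | 3-[2,4-bis(methoxymethoxy)phenyl]-1-{2-hydroxy-6-methoxy-3,5-bis(3-methylbut-2-en-1-yl)-4-[(triisopropylsilyl)oxy]phenyl}prop-2-yn-1-one | COCOc1ccc(C#CC(=O)c2c(O)c(CC=C(C)C)c(O[Si](C(C)C)(C(C)C)C(C)C)c(CC=C(C)C)c2OC)c(OCOC)c1 | intermediate (not isolated)
22 | 2-[2,4-bis(methoxymethoxy)phenyl]-5-methoxy-6,8-bis(3-methylbut-2-en-1-yl)-7-[(triisopropylsilyl)oxy]-4H-chromen-4-one | COCOc1ccc(-c2cc(=O)c3c(OC)c(CC=C(C)C)c(O[Si](C(C)C)(C(C)C)C(C)C)c(CC=C(C)C)c3o2)c(OCOC)c1 | intermediate
23 | 2-[2,4-bis(methoxymethoxy)phenyl]-7-hydroxy-5-methoxy-6,8-bis(3-methylbut-2-en-1-yl)-4H-chromen-4-one | COCOc1ccc(-c2cc(=O)c3c(OC)c(CC=C(C)C)c(O)c(CC=C(C)C)c3o2)c(OCOC)c1 | intermediate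
24 | 2-[2,4-bis(methoxymethoxy)phenyl]-5,7-dihydroxy-6,8-bis(3-methylbut-2-en-1-yl)-4H-chromen-4-one | COCOc1ccc(-c2cc(=O)c3c(O)c(CC=C(C)C)c(O)c(CC=C(C)C)c3o2)c(OCOC)c1 | intermediate
25 | 2-(2,4-dihydroxyphenyl)-5,7-dihydroxy-6,8-bis(3-methylbut-2-en-1-yl)-4H-chromen-4-one | CC(C)=CCc1c(O)c(CC=C(C)C)c2oc(-c3ccc(O)cc3O)cc(=O)c2c1O | target

**Step count and risk**

Total step count: 12. Longest linear sequence: 8 steps (steps 1, 2, 7, 8, 9, 10, 11, 12; the branch through steps 3 and 4 is equally long).

Step 7 (key step).
- Risk: the four-electron opening of 7 is slowed by the vinylogous-ester stabilisation of its 3-methoxy enone. The temperature needed may then reach the range where 11 isomerises by 1,3-silyl shift from oxygen to carbon, or where vinylketene 15 dimerises. The sequence may also stall at 16.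
- Fallback (directed metalation, no pericyclic step): commercial 5-methoxybenzene-1,3-diol F1 is protected with MOMCl/i-Pr2NEt as 1-methoxy-3,5-bis(methoxymethoxy)benzene F2. Lithiation with n-BuLi between the two MOM ethers and alkylation with 2 (CuI cat.) should give 5-methoxy-1,3-bis(methoxymethoxy)-2-(3-methylbut-2-en-1-yl)benzene F3. A second lithiation, at one of the two equivalent positions between a MOM ether and the methoxy group, and alkylation with 2 gives 1-methoxy-3,5-bis(methoxymethoxy)-2,4-bis(3-methylbut-2-en-1-yl)benzene F4. Brief HCl/MeOH frees 5-methoxy-2,4-bis(3-methylbut-2-en-1-yl)benzene-1,3-diol F5. NIS as in step 8 gives 4-iodo-5-methoxy-2,6-bis(3-methylbut-2-en-1-yl)benzene-1,3-diol F6. The conditions of step 9 with 14 then close ring C through the only hydroxyl ortho to iodine. The fallback sets out from 2 and 14 and comes back to the route at 23.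

Step 8.
- Risk: iodine-induced cyclisation of the ortho-prenyl phenol (iodoetherification through the iodonium ion of the prenyl group next to the free hydroxyl) competing with substitution on the ring.
- Fallback (no electrophilic halogen): magnesium-mediated ortho-formylation of 19 (MgCl2, Et3N, paraformaldehyde, MeCN, reflux; Casnati–Skattebøl) should give 2-hydroxy-6-methoxy-3,5-bis(3-methylbut-2-en-1-yl)-4-[(triisopropylsilyl)oxy]benzaldehyde F7. Addition of the lithium acetylide of 14 (excess, THF, −78 to 0 °C) gives racemic 2-{3-[2,4-bis(methoxymethoxy)phenyl]-1-hydroxyprop-2-yn-1-yl}-3-methoxy-4,6-bis(3-methylbut-2-en-1-yl)-5-[(triisopropylsilyl)oxy]phenol F8. MnO2 in CH2Cl2 oxidises F8 to ynone 21, which Et2NH in EtOH cyclises to 22. The fallback sets out from 19 and 14 and comes back at 21.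

Step 9.
- Risk: slow oxidative addition at the doubly ortho-substituted, electron-rich iodide, which lets side processes win. These are aminocarbonylation by the amine solvent, direct alkynylation followed by closure to a benzofuran, and 5-exo closure of 21 to the aurone.
- Fallback (no palladium, no carbon monoxide): 14 is lithiated and acylated with N-methoxy-N-methylcarbamoyl chloride to give 3-[2,4-bis(methoxymethoxy)phenyl]-N-methoxy-N-methylprop-2-ynamide F9. Iodophenol 20 is deprotonated with NaH, subjected to iodine–lithium exchange with t-BuLi at −78 °C and added to F9. Collapse of the Weinreb adduct on work-up gives ynone 21, which Et2NH in EtOH cyclises to 22. The fallback sets out from 20 and 14 and comes back at 21.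

Step 4.
- Risk: enolisation of the β,γ-unsaturated ester at its doubly activated α-CH2 instead of carbenoid addition, migration of the double bond into conjugation under the strongly basic conditions, and silylation of the ynolate on carbon.
- Fallback (ynolate by acetylide oxidation): alkylation of lithium (trimethylsilyl)acetylide with 2 (THF/DMPU) gives trimethyl(5-methylhex-4-en-1-yn-1-yl)silane F10, and K2CO3/MeOH gives 5-methylhex-4-en-1-yne F11. Deprotonation with n-BuLi and oxidation of the acetylide with lithium tert-butyl peroxide (from t-BuOOH and LiN(SiMe3)2) gives ynolate 10, which is trapped with i-Pr3SiOTf as 11. The fallback sets out from 2 and comes back at 10.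

Step 11.
- Risk: Lewis-acid or adventitious HI-induced addition of the 7- or 5-hydroxyl across a prenyl double bond, and partial loss of the MOM ethers, which would complicate isolation.
- Fallback (O5 carried as a silyl ether, so no demethylation): ketene 6 and siloxyalkyne 11 give 2-(3-methylbut-2-en-1-yl)-3-[(triisopropylsilyl)oxy]cyclobut-2-en-1-one F12 by (2+2) cycloaddition. Heating F12 with a second portion of 11 as in step 7 gives 2,4-bis(3-methylbut-2-en-1-yl)-3,5-bis[(triisopropylsilyl)oxy]phenol F13. Iodination as in step 8 gives 2-iodo-4,6-bis(3-methylbut-2-en-1-yl)-3,5-bis[(triisopropylsilyl)oxy]phenol F14. Carbonylative annulation with 14 as in step 9 gives 2-[2,4-bis(methoxymethoxy)phenyl]-6,8-bis(3-methylbut-2-en-1-yl)-5,7-bis[(triisopropylsilyl)oxy]-4H-chromen-4-one F15, and Bu4NF/AcOH removes both silyl groups. The fallback sets out from 6, 11 and 14 and comes back at 24.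

**Further compounds**

F1 | step 7 | 5-methoxybenzene-1,3-diol | COc1cc(O)cc(O)c1
F2 | step 7 | 1-methoxy-3,5-bis(methoxymethoxy)benzene | COCOc1cc(OC)cc(OCOC)c1
F3 | step 7 | 5-methoxy-1,3-bis(methoxymethoxy)-2-(3-methylbut-2-en-1-yl)benzene | COCOc1cc(OC)cc(OCOC)c1CC=C(C)C
F4 | step 7 | 1-methoxy-3,5-bis(methoxymethoxy)-2,4-bis(3-methylbut-2-en-1-yl)benzene | COc1cc(OCOC)c(CC=C(C)C)c(OCOC)c1CC=C(C)C
F5 | step 7 | 5-methoxy-2,4-bis(3-methylbut-2-en-1-yl)benzene-1,3-diol | COc1cc(O)c(CC=C(C)C)c(O)c1CC=C(C)C
F6 | step 7 | 4-iodo-5-methoxy-2,6-bis(3-methylbut-2-en-1-yl)benzene-1,3-diol | COc1c(I)c(O)c(CC=C(C)C)c(O)c1CC=C(C)C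
F7 | step 8 | 2-hydroxy-6-methoxy-3,5-bis(3-methylbut-2-en-1-yl)-4-[(triisopropylsilyl)oxy]benzaldehyde | COc1c(C=O)c(O)c(CC=C(C)C)c(O[Si](C(C)C)(C(C)C)C(C)C)c1CC=C(C)C
F8 | step 8 | 2-{3-[2,4-bis(methoxymethoxy)phenyl]-1-hydroxyprop-2-yn-1-yl}-3-methoxy-4,6-bis(3-methylbut-2-en-1-yl)-5-[(triisopropylsilyl)oxy]phenol (racemic) | COCOc1ccc(C#CC(O)c2c(O)c(CC=C(C)C)c(O[Si](C(C)C)(C(C)C)C(C)C)c(CC=C(C)C)c2OC)c(OCOC)c1
F9 | step 9 | 3-[2,4-bis(methoxymethoxy)phenyl]-N-methoxy-N-methylprop-2-ynamide | COCOc1ccc(C#CC(=O)N(C)OC)c(OCOC)c1
F10 | step 4 | trimethyl(5-methylhex-4-en-1-yn-1-yl)silane | CC(C)=CCC#C[Si](C)(C)C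
F11 | step 4 | 5-methylhex-4-en-1-yne | CC(C)=CCC#C
F12 | step 11 | 2-(3-methylbut-2-en-1-yl)-3-[(triisopropylsilyl)oxy]cyclobut-2-en-1-one | CC(C)=CCC1=C(O[Si](C(C)C)(C(C)C)C(C)C)CC1=O
F13 | step 11 | 2,4-bis(3-methylbut-2-en-1-yl)-3,5-bis[(triisopropylsilyl)oxy]phenol | CC(C)=CCc1c(O)cc(O[Si](C(C)C)(C(C)C)C(C)C)c(CC=C(C)C)c1O[Si](C(C)C)(C(C)C)C(C)C
F14 | step 11 | 2-iodo-4,6-bis(3-methylbut-2-en-1-yl)-3,5-bis[(triisopropylsilyl)oxy]phenol | CC(C)=CCc1c(O)c(I)c(O[Si](C(C)C)(C(C)C)C(C)C)c(CC=C(C)C)c1O[Si](C(C)C)(C(C)C)C(C)C
F15 | step 11 | 2-[2,4-bis(methoxymethoxy)phenyl]-6,8-bis(3-methylbut-2-en-1-yl)-5,7-bis[(triisopropylsilyl)oxy]-4H-chromen-4-one | COCOc1ccc(-c2cc(=O)c3c(O[Si](C(C)C)(C(C)C)C(C)C)c(CC=C(C)C)c(O[Si](C(C)C)(C(C)C)C(C)C)c(CC=C(C)C)c3o2)c(OCOC)c1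
A1 | alternative 1 | 2-[2,4-bis(methoxymethoxy)phenyl]-5,7-dihydroxy-6,8-bis(3-methylbut-2-en-1-yl)-4H-chromen-4-one | CC(C)=CCc1c(O)c(CC=C(C)C)c2oc(-c3ccc(OCOC)cc3OCOC)cc(=O)c2c1O
A2 | alternative 1 | methyl 4-{6-[2,4-bis(methoxymethoxy)phenyl]-4-oxo-4H-pyran-2-yl}-2,4-bis(3-methylbut-2-en-1-yl)-3-oxobutanoate (mixture of diastereomers) | COC(=O)C(CC=C(C)C)C(=O)C(CC=C(C)C)c1cc(=O)cc(-c2ccc(OCOC)cc2OCOC)o1
A3 | alternative 2 | 2-[2,4-bis(methoxymethoxy)phenyl]-5,7-bis(methoxymethoxy)-6,8-bis(3-methylbut-2-en-1-yl)-4H-chromen-4-one | CC(C)=CCc1c(OCOC)c(CC=C(C)C)c2oc(-c3ccc(OCOC)cc3OCOC)cc(=O)c2c1OCOC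
A4 | alternative 2 | 3,5-bis(methoxymethoxy)-4,6-bis(3-methylbut-2-en-1-yl)-2-(trimethylsilyl)phenyl trifluoromethanesulfonate | COCOc1c(CC=C(C)C)c(OCOC)c(CC=C(C)C)c(OS(=O)(=O)C(F)(F)F)c1[Si](C)(C)C
A5 | alternative 2 | 3-[2,4-bis(methoxymethoxy)phenyl]prop-2-ynoic acid | COCOc1ccc(C#CC(=O)O)c(OCOC)c1
A6 | alternative 3 | 2-[2,4-bis(methoxymethoxy)phenyl]-5-hydroxy-7-(methoxymethoxy)-6,8-bis(3-methylbut-2-en-1-yl)-4H-chromen-4-one | CC(C)=CCc1c(OCOC)c(CC=C(C)C)c2oc(-c3ccc(OCOC)cc3OCOC)cc(=O)c2c1O
A7 | alternative 3 | 2,6-dihydroxy-4-(methoxymethoxy)-3,5-bis(3-methylbut-2-en-1-yl)benzaldehyde | O=Cc1c(O)c(CC=C(C)C)c(OCOC)c(CC=C(C)C)c1O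
A8 | alternative 3 | 1-[2,4-bis(methoxymethoxy)phenyl]-2-[dimethyl(oxo)-λ6-sulfanylidene]ethan-1-one | COCOc1ccc(C(=O)C=S(C)(C)=O)c(OCOC)c1
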